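Numbering convention used throughout: in the diester names C1 is the methyl ester carbon, C2 carries ring A, C3 carries the benzyl group of ring B, and C4 is the second carboxyl carbon. In the butanoate and acid names the locants run from the other end.

## Analysis of the target

Asperteretal G1 (23) is an open-chain 2,3-disubstituted succinic acid: C1 is a methyl ester and C4 a free carboxylic acid. C2 bears ring A (4-hydroxyphenyl) directly, and C3 bears ring B (4-hydroxy-3-(3-methylbut-2-enyl)phenyl) through a CH2 group. The two adjacent stereocentres are 2S and 3R; with the C1–C4 chain drawn as a zigzag, the aryl group on C2 and the benzyl group on C3 lie on the same side. There is no ring to relay stereochemistry, and C2–H is both benzylic and alpha to an ester, so this centre epimerises under base. The prenyl olefin cyclises onto the neighbouring phenol under acid (2,2-dimethylchroman) and tolerates neither ozone nor hydrogenation. The two carboxyl termini and the two phenols must also be told apart. The route rests on one feature: the prenyl group sits on the ring-B carbon ortho to the ring-B oxygen. That is the pattern left by an aromatic Claisen shift of a 1,1-dimethylallyl aryl ether, so the most fragile group can be made last, under neutral heat.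

## Retrosynthetic reasoning

**23 from 22.** The last operation only unmasks heteroatoms. Ring A is held as a triisopropylsilyl ether and C4 as a 2-(trimethylsilyl)ethyl ester, so one fluoride treatment cleaves an O–Si bond and, by beta-elimination, the ester O–C bond. This avoids strong acid (which would close the chroman) and hydroxide (which would epimerise C2 and attack the methyl ester).

**22 from 20 (key disconnection).** The bond between the ring-B ortho carbon and the prenyl CH2 is cut, leading back to the 1,1-dimethylallyl ether 20. This bond is chosen because a [3,3] shift makes it with fixed regiochemistry and allyl inversion, through dienone 21, without reagents. All oxidative, acidic and reductive steps can therefore be placed before the prenyl group exists.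

**20 from 19, and 19 from 16 and 17.** A tertiary allyl aryl ether cannot be made by direct substitution. The O–C bond is therefore formed at the alkyne stage by copper-catalysed propargylic substitution of the activated alkynol 17 (as 18) with phenol 16, and the alkyne 19 is then semi-hydrogenated. Phenol 16 comes from benzyl ether 15 by hydrogenolysis; the benzyl group marks ring B while ring A carries silicon.

**15 from 14.** The C2–ring A bond is traced to a 1,2-aryl shift. A methyl ester with an aryl group on the adjacent carbon is the product of solvolysis of an aryl dimethyl ketal carrying a sulfonate on the neighbouring carbon, as in 14. The shift inverts the migration terminus, so C2 is derived from a carbinol centre of defined configuration. The ketal carbon becomes the C1 methyl ester, so the two ends of the succinate are differentiated by the same event.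

**14 from 13, 12, and then 8 plus 10.** Mesylate 14 comes from hydroxy ketal 13 and that from hydroxy ketone 12. The ketone C–aryl bond is cut to Weinreb amide 8 and the arylmagnesium reagent 11, made from bromide 10 and ultimately from 4-bromophenol 9. The chelated adduct stops at the ketone stage.

**8 from 7, 6, 5 and 4.** The two carboxyl groups of diacid 5 are distinguished by ring size: the alpha-hydroxy acid closes a five-membered dioxolanone (6), leaving the C4 acid free for conversion into the fluoride-labile ester 7. The dioxolanone then serves as the activated acyl group that is opened to amide 8. Diacid 5 is the saponification product of diester 4.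

**4 from 1 and 2.** The C3–CH2 bond is cut to dimethyl (S)-malate 1 and 4-benzyloxybenzyl bromide 2. Alkylation of the chelated dianion 3 occurs anti to the carbinol substituent and sets 3R from the 2S centre of the chiral pool. The later inversion at C2 then gives the syn aryl/benzyl relationship of the target.

## Alternatives that were turned down

**Alternative 1: Ireland–Claisen construction of the C2–C3 bond.**
- Disconnection and key step: the central C2–C3 bond is cut. The allylic arylacetate A2 would be converted into its silyl ketene acetal and rearranged through a chair to acid A1, forming the bond and both stereocentres by chirality transfer from the carbinol centre. The propenyl group of A1 is the latent C4 carboxyl and the ring-B bromide the latent prenyl group.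
- For: it is convergent, it makes the key C–C bond, and it sets both centres in one step from two simple halves. On convergence and bond construction it is stronger than the chosen route.
- Against: the C2 configuration depends on the enolate geometry of an arylacetate, which must be controlled and kept through silylation. A2 needs an enantioenriched secondary allylic alcohol, which costs extra steps. After the key step the acid must be esterified and the propenyl group cleaved oxidatively to the carboxyl. That cleavage forbids an early prenyl group and forces a late cross-coupling at the aryl bromide, with linear/branched allyl-transfer problems and basic conditions next to an epimerisable C2.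
- Comparison: the chosen route is longer and linear. In exchange both centres come from stereospecific, substrate-defined steps, and the prenyl group arrives without a metal, with regiochemistry fixed by a cyclic transition state.

**Alternative 2: carboxylate-directed C–H arylation to attach ring B.**
- Disconnection and key step: the ring B–CH2 bond is cut. The free carboxylate of acid A4 would direct divalent palladium (Pd(OAc)2 with an amino-acid-type ligand and a silver salt such as Ag2CO3) to the C3 methyl group, and the palladacycle would couple with aryl iodide A5 to give A3.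
- For: it is the most convergent option, ring B arrives with the prenyl group in place, and the acid needs no protection. On step count after the stereocentres are set it is stronger.
- Against: A4 already contains both stereocentres, so the central stereochemical problem is only moved. The coupling runs hot with silver and carbonate, next to an alpha-aryl ester centre that epimerises. The prenyl olefin of A5 and A3 is exposed to electrophilic palladium and silver (insertion, allylic activation, isomerisation).
- Comparison: the riskiest step would consume the stereodefined fragment and would test the prenyl group under the harshest conditions of the sequence. In the chosen route the prenyl group is formed under neutral heat.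

**Alternative 3: cathodic nickel-mediated carboxylation at C3.**
- Disconnection and key step: the C3–CO2H bond is cut. A chiral zerovalent nickel complex generated at the cathode would couple the unsaturated ester A7 with carbon dioxide at C3, and protonation of the resulting enolate at C2 would give A6.
- For: it is the shortest route, the free acid is formed directly and is automatically different from the methyl ester, and A7 is easy to assemble. On step and atom economy it is clearly stronger.
- Against: only C3 is set by the catalyst; C2 is set by protonation of an enolate at an epimerisable position, with no reliable control. Enantioselective carboxylation of a trisubstituted beta-benzyl alpha-aryl acrylate has no close analogy. The olefin of A7 can migrate into conjugation with ring B. The prenyl olefin is exposed to low-valent nickel and nickel hydrides, and the acrylate can be reduced directly at the cathode.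
- Comparison: the chosen route gives up brevity for stereocentres whose configuration follows from known stereospecific steps.

Key step: step 14

Remark on the chemistry: ring A is carried as a triisopropylsilyl ether rather than a tert-butyldimethylsilyl ether. The aryl silyl ether has to survive acidic ketalisation, hot aqueous methanol and DBU before the rearrangement, and it is still cleaved by fluoride in the last step.

## Route

Step 1
Reactants: 1 dimethyl (S)-malate; 2 4-benzyloxybenzyl bromide
Product: 4 dimethyl (2S,3R)-3-{[4-(benzyloxy)phenyl]methyl}-2-hydroxybutanedioate, via dilithium alkoxide-enolate 3 (not isolated)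
Conditions: LiN(SiMe3)2 (2.2 equiv), THF, −78 → −20 °C; then 2, −78 → 0 °C; aq. NH4Cl
Reagents that add atoms: none
Why: Fráter–Seebach alkylation: the chelated dianion 3 should be attacked by the benzylic bromide on the face of C3 remote from the substituent on the alkoxide carbon, so the new centre is set 3R (2,3-anti) under control of the untouched 2S carbinol; the minor syn isomer should be removable by chromatography.

Step 2
Reactants: 4 dimethyl (2S,3R)-3-{[4-(benzyloxy)phenyl]methyl}-2-hydroxybutanedioate
Product: 5 (2S,3R)-3-{[4-(benzyloxy)phenyl]methyl}-2-hydroxybutanedioic acid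
Conditions: LiOH·H2O (3 equiv), THF/H2O, 0 °C → rt; then 1 M HCl
Reagents that add atoms: lithium hydroxide, [Li+].[OH-]
Why: Ester saponification; once each ester is a carboxylate the alpha position is no longer acidic enough to epimerise, and the benzyl ether is inert.

Step 3
Reactants: 5 (2S,3R)-3-{[4-(benzyloxy)phenyl]methyl}-2-hydroxybutanedioic acid
Product: 6 (2R)-3-[4-(benzyloxy)phenyl]-2-[(4S)-2,2-dimethyl-5-oxo-1,3-dioxolan-4-yl]propanoic acid
Conditions: Me2C(OMe)2, TsOH·H2O (cat.), CH2Cl2, rt
Reagents that add atoms: 2,2-dimethoxypropane, COC(C)(C)OC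
Why: Acid-catalysed transacetalisation; the alpha-hydroxy acid should close the five-membered 1,3-dioxolan-4-one in preference to the six-membered ring available to the beta-carboxyl, which leaves the C4 acid free and so differentiates the two termini without touching either stereocentre.

Step 4
Reactants: 6 (2R)-3-[4-(benzyloxy)phenyl]-2-[(4S)-2,2-dimethyl-5-oxo-1,3-dioxolan-4-yl]propanoic acid
Product: 7 2-(trimethylsilyl)ethyl (2R)-3-[4-(benzyloxy)phenyl]-2-[(4S)-2,2-dimethyl-5-oxo-1,3-dioxolan-4-yl]propanoate
Conditions: Me3SiCH2CH2OH, DCC, DMAP (cat.), CH2Cl2, 0 °C → rt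
Reagents that add atoms: 2-(trimethylsilyl)ethanol, C[Si](C)(C)CCO
Why: Steglich esterification; the near-neutral carbodiimide coupling at low temperature should leave the dioxolanone closed and the alpha centre unepimerised, and it installs the fluoride-labile ester needed at the end.

Step 5
Reactants: 7 2-(trimethylsilyl)ethyl (2R)-3-[4-(benzyloxy)phenyl]-2-[(4S)-2,2-dimethyl-5-oxo-1,3-dioxolan-4-yl]propanoate
Product: 8 2-(trimethylsilyl)ethyl (2R,3S)-2-{[4-(benzyloxy)phenyl]methyl}-3-hydroxy-4-[methoxy(methyl)amino]-4-oxobutanoate
Conditions: MeNHOMe·HCl, i-PrMgCl, THF, −20 °C; then 7, −20 → 0 °C; aq. NH4Cl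
Reagents that add atoms: N,O-dimethylhydroxylamine hydrochloride, CNOC.Cl
Why: Aminolysis of an activated lactone by a preformed magnesium amide (Weinreb amide synthesis); the acylal-type dioxolanone carbonyl is far more electrophilic than the hindered alpha-branched ester, so it should open selectively with loss of acetone to give the alpha-hydroxy amide.

Step 6
Reactants: 9 4-bromophenol
Product: 10 (4-bromophenoxy)tri(propan-2-yl)silane
Conditions: i-Pr3SiCl, imidazole, DMF, rt
Reagents that add atoms: chlorotri(propan-2-yl)silane, CC(C)[Si](Cl)(C(C)C)C(C)C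
Why: Standard silylation of a phenol; the bulky silyl ether tolerates Grignard formation, catalytic acid, hot aqueous methanol and amine bases, yet is cleaved by fluoride.

Step 7
Reactants: 8 2-(trimethylsilyl)ethyl (2R,3S)-2-{[4-(benzyloxy)phenyl]methyl}-3-hydroxy-4-[methoxy(methyl)amino]-4-oxobutanoate; 10 (4-bromophenoxy)tri(propan-2-yl)silane
Product: 12 2-(trimethylsilyl)ethyl (2R,3S)-2-{[4-(benzyloxy)phenyl]methyl}-3-hydroxy-4-oxo-4-{4-[tri(propan-2-yl)silyloxy]phenyl}butanoate, via arylmagnesium bromide 11 (not isolated)
Conditions: 10, Mg, THF, 45 °C; 8, i-PrMgCl (1.0 equiv), THF, −20 °C, then 11 (1.5 equiv), −20 → 0 °C; aq. NH4Cl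
Reagents that add atoms: none
Why: Weinreb ketone synthesis; after the hydroxyl is deprotonated, 11 should add to the amide to give a magnesium chelate that does not collapse until the quench, which prevents over-addition and keeps the carbinol centre from enolising, while the alpha-branched ester reacts more slowly at or below 0 °C.

Step 8
Reactants: 12 2-(trimethylsilyl)ethyl (2R,3S)-2-{[4-(benzyloxy)phenyl]methyl}-3-hydroxy-4-oxo-4-{4-[tri(propan-2-yl)silyloxy]phenyl}butanoate
Product: 13 2-(trimethylsilyl)ethyl (2R,3S)-2-{[4-(benzyloxy)phenyl]methyl}-3-hydroxy-4,4-dimethoxy-4-{4-[tri(propan-2-yl)silyloxy]phenyl}butanoate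
Conditions: HC(OMe)3, MeOH, camphorsulfonic acid (cat.), 40 °C; then Et3N
Reagents that add atoms: trimethyl orthoformate, COC(OC)OC; methanol, CO
Why: Acid-catalysed ketalisation of an alpha-hydroxy aryl ketone, driven by the orthoformate as water scavenger; the triisopropylsilyl aryl ether and the hindered ester should tolerate catalytic sulfonic acid, and no bond to a stereocentre is broken.

Step 9
Reactants: 13 2-(trimethylsilyl)ethyl (2R,3S)-2-{[4-(benzyloxy)phenyl]methyl}-3-hydroxy-4,4-dimethoxy-4-{4-[tri(propan-2-yl)silyloxy]phenyl}butanoate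
Product: 14 2-(trimethylsilyl)ethyl (2R,3S)-2-{[4-(benzyloxy)phenyl]methyl}-4,4-dimethoxy-3-(methanesulfonyloxy)-4-{4-[tri(propan-2-yl)silyloxy]phenyl}butanoate
Conditions: MsCl, Et3N, CH2Cl2, −20 → 0 °C; used crude
Reagents that add atoms: methanesulfonyl chloride, CS(=O)(=O)Cl
Why: Sulfonylation through the sulfene reaches even a hindered secondary alcohol and leaves the C–O bond, and so the configuration, intact; low temperature and short contact should avoid beta-elimination toward the ester alpha-hydrogen and premature ionisation.

Step 10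
Reactants: 14 2-(trimethylsilyl)ethyl (2R,3S)-2-{[4-(benzyloxy)phenyl]methyl}-4,4-dimethoxy-3-(methanesulfonyloxy)-4-{4-[tri(propan-2-yl)silyloxy]phenyl}butanoate
Product: 15 1-methyl 4-[2-(trimethylsilyl)ethyl] (2S,3R)-3-{[4-(benzyloxy)phenyl]methyl}-2-{4-[tri(propan-2-yl)silyloxy]phenyl}butanedioate
Conditions: CaCO3, MeOH/H2O (7:3), 80 °C
Reagents that add atoms: water, O
Why: Stereospecific 1,2-aryl shift of an alpha-sulfonyloxy ketal (the rearrangement used for 2-arylpropanoates): the electron-rich aryl group should bridge anti to the departing mesylate and the resulting dialkoxycarbenium ion is hydrolysed to the methyl ester. Migration inverts the former carbinol carbon, which sets C2 as 2S, syn to the benzyl group, while C3 is untouched; CaCO3 takes up the sulfonic acid.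

Step 11
Reactants: 15 1-methyl 4-[2-(trimethylsilyl)ethyl] (2S,3R)-3-{[4-(benzyloxy)phenyl]methyl}-2-{4-[tri(propan-2-yl)silyloxy]phenyl}butanedioate
Product: 16 1-methyl 4-[2-(trimethylsilyl)ethyl] (2S,3R)-3-[(4-hydroxyphenyl)methyl]-2-{4-[tri(propan-2-yl)silyloxy]phenyl}butanedioate
Conditions: H2 (1 atm), Pd/C (10 %), EtOAc, rt
Reagents that add atoms: none
Why: Hydrogenolysis of a benzyl aryl ether; nothing else in the molecule is reducible under these neutral conditions, and only the ring-B phenol is released.

Step 12
Reactants: 16 1-methyl 4-[2-(trimethylsilyl)ethyl] (2S,3R)-3-[(4-hydroxyphenyl)methyl]-2-{4-[tri(propan-2-yl)silyloxy]phenyl}butanedioate; 17 2-methylbut-3-yn-2-ol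
Product: 19 1-methyl 4-[2-(trimethylsilyl)ethyl] (2S,3R)-3-{[4-(2-methylbut-3-yn-2-yloxy)phenyl]methyl}-2-{4-[tri(propan-2-yl)silyloxy]phenyl}butanedioate, via propargylic trifluoroacetate 18 (not isolated)
Conditions: 17, (CF3CO)2O, DBU, MeCN, −5 °C; then 16, CuCl2·2H2O (cat.), DBU (1.2 equiv), MeCN, −5 → 0 °C
Reagents that add atoms: none
Why: Copper-catalysed propargylic etherification: the copper acetylide of 18 should ionise to a copper-stabilised propargylic cation that the phenoxide captures at the tertiary carbon, giving the O-alkylated 1,1-dimethylpropargyl ether only; low temperature and a small excess of base should spare C2 and the silyl ether.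

Step 13
Reactants: 19 1-methyl 4-[2-(trimethylsilyl)ethyl] (2S,3R)-3-{[4-(2-methylbut-3-yn-2-yloxy)phenyl]methyl}-2-{4-[tri(propan-2-yl)silyloxy]phenyl}butanedioate
Product: 20 1-methyl 4-[2-(trimethylsilyl)ethyl] (2S,3R)-3-{[4-(2-methylbut-3-en-2-yloxy)phenyl]methyl}-2-{4-[tri(propan-2-yl)silyloxy]phenyl}butanedioate
Conditions: H2 (1 atm), Pd/CaCO3–Pb(OAc)2, quinoline, EtOAc, rt
Reagents that add atoms: none
Why: Semi-hydrogenation of a terminal alkyne over lead-poisoned palladium should stop at the vinyl group; the poisoned catalyst is not expected to hydrogenolyse the tertiary ether, and hydrogen uptake is monitored to avoid over-reduction.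

Step 14
Reactants: 20 1-methyl 4-[2-(trimethylsilyl)ethyl] (2S,3R)-3-{[4-(2-methylbut-3-en-2-yloxy)phenyl]methyl}-2-{4-[tri(propan-2-yl)silyloxy]phenyl}butanedioate
Product: 22 1-methyl 4-[2-(trimethylsilyl)ethyl] (2S,3R)-3-{[4-hydroxy-3-(3-methylbut-2-enyl)phenyl]methyl}-2-{4-[tri(propan-2-yl)silyloxy]phenyl}butanedioate, via ortho-dienone 21 (not isolated)
Conditions: PhNEt2, 120–130 °C, argon
Reagents that add atoms: none
Why: On heating, ether 20 should undergo a concerted suprafacial [3,3]-sigmatropic shift through a chair-like six-membered transition state, in which the O–C(CH3)2 bond breaks while the terminal vinyl CH2 bonds to the ring-B carbon ortho to oxygen, giving dienone 21, which enolises at once to phenol 22. The closest known reaction type is the aromatic Claisen rearrangement of aryl 1,1-dimethylallyl ethers to ortho-prenylphenols. No ring is closed, so no mode of closure applies, and no stereocentre is created in 22, because the sp3 ring carbon of 21 is lost on tautomerisation and the new olefin carries two identical methyl groups. The step needs ring selectivity, positional selectivity and the linear prenyl isomer: only ring B carries an allyl ether (ring A is a silyl ether), its two ortho positions are equivalent and its para position is blocked by the CH2 link to C3, and the allyl inversion built into the cyclic transition state turns the tertiary ether carbon into the olefin terminus. The geminal methyl groups weaken the breaking C–O bond and favour the reactive conformer, so moderate heating should suffice. The weakly basic amine solvent scavenges traces of acid that would ionise the tertiary ether or cyclise 22 to a 2,2-dimethylchroman. It is too weak a base to remove the C2 proton, so the 2S and 3R centres, both esters and the silyl ether should pass through unchanged.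

Step 15
Reactants: 22 1-methyl 4-[2-(trimethylsilyl)ethyl] (2S,3R)-3-{[4-hydroxy-3-(3-methylbut-2-enyl)phenyl]methyl}-2-{4-[tri(propan-2-yl)silyloxy]phenyl}butanedioate
Product: 23 asperteretal G1, (2R,3S)-2-{[4-hydroxy-3-(3-methylbut-2-enyl)phenyl]methyl}-3-(4-hydroxyphenyl)-4-methoxy-4-oxobutanoic acid
Conditions: Bu4NF, AcOH, THF, 0 °C → rt; pH 4 buffer work-up
Reagents that add atoms: none
Why: Fluoride-induced desilylation: attack at the aryl silyl ether frees the ring-A phenol, and attack at the trimethylsilyl group triggers beta-elimination of ethene to free the C4 carboxylate. Acetic acid buffers the medium so that C2–H is not removed and the methyl ester is not touched, and no acid strong enough to cyclise the prenylphenol is present.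

## Compound list

1 | dimethyl (S)-malate | COC(=O)C[C@H](O)C(=O)OC | starting material
2 | 4-benzyloxybenzyl bromide | BrCc1ccc(OCc2ccccc2)cc1 | starting material
3 | dilithium (1E,3S)-1,4-dimethoxy-4-oxobut-1-ene-1,3-bis(olate) | [Li+].[Li+].COC(=O)[C@@H]([O-])/C=C(\[O-])OC | intermediate
4 | dimethyl (2S,3R)-3-{[4-(benzyloxy)phenyl]methyl}-2-hydroxybutanedioate | COC(=O)[C@@H](O)[C@@H](Cc1ccc(OCc2ccccc2)cc1)C(=O)OC | intermediate
5 | (2S,3R)-3-{[4-(benzyloxy)phenyl]methyl}-2-hydroxybutanedioic acid | OC(=O)[C@@H](O)[C@@H](Cc1ccc(OCc2ccccc2)cc1)C(=O)O | intermediate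
6 | (2R)-3-[4-(benzyloxy)phenyl]-2-[(4S)-2,2-dimethyl-5-oxo-1,3-dioxolan-4-yl]propanoic acid | O=C1OC(C)(C)O[C@H]1[C@@H](Cc1ccc(OCc2ccccc2)cc1)C(=O)O | intermediate
7 | 2-(trimethylsilyl)ethyl (2R)-3-[4-(benzyloxy)phenyl]-2-[(4S)-2,2-dimethyl-5-oxo-1,3-dioxolan-4-yl]propanoate | O=C1OC(C)(C)O[C@H]1[C@@H](Cc1ccc(OCc2ccccc2)cc1)C(=O)OCC[Si](C)(C)C | intermediate
8 | 2-(trimethylsilyl)ethyl (2R,3S)-2-{[4-(benzyloxy)phenyl]methyl}-3-hydroxy-4-[methoxy(methyl)amino]-4-oxobutanoate | CON(C)C(=O)[C@@H](O)[C@@H](Cc1ccc(OCc2ccccc2)cc1)C(=O)OCC[Si](C)(C)C | intermediate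
9 | 4-bromophenol | Oc1ccc(Br)cc1 | starting material
10 | (4-bromophenoxy)tri(propan-2-yl)silane | CC(C)[Si](Oc1ccc(Br)cc1)(C(C)C)C(C)C | intermediate
11 | bromo{4-[tri(propan-2-yl)silyloxy]phenyl}magnesium | CC(C)[Si](Oc1ccc([Mg]Br)cc1)(C(C)C)C(C)C | intermediate
12 | 2-(trimethylsilyl)ethyl (2R,3S)-2-{[4-(benzyloxy)phenyl]methyl}-3-hydroxy-4-oxo-4-{4-[tri(propan-2-yl)silyloxy]phenyl}butanoate | CC(C)[Si](Oc1ccc(cc1)C(=O)[C@@H](O)[C@@H](Cc1ccc(OCc2ccccc2)cc1)C(=O)OCC[Si](C)(C)C)(C(C)C)C(C)C | intermediate
13 | 2-(trimethylsilyl)ethyl (2R,3S)-2-{[4-(benzyloxy)phenyl]methyl}-3-hydroxy-4,4-dimethoxy-4-{4-[tri(propan-2-yl)silyloxy]phenyl}butanoate | CC(C)[Si](Oc1ccc(cc1)C(OC)(OC)[C@@H](O)[C@@H](Cc1ccc(OCc2ccccc2)cc1)C(=O)OCC[Si](C)(C)C)(C(C)C)C(C)C | intermediate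
14 | 2-(trimethylsilyl)ethyl (2R,3S)-2-{[4-(benzyloxy)phenyl]methyl}-4,4-dimethoxy-3-(methanesulfonyloxy)-4-{4-[tri(propan-2-yl)silyloxy]phenyl}butanoate | CC(C)[Si](Oc1ccc(cc1)C(OC)(OC)[C@@H](OS(C)(=O)=O)[C@@H](Cc1ccc(OCc2ccccc2)cc1)C(=O)OCC[Si](C)(C)C)(C(C)C)C(C)C | intermediate
15 | 1-methyl 4-[2-(trimethylsilyl)ethyl] (2S,3R)-3-{[4-(benzyloxy)phenyl]methyl}-2-{4-[tri(propan-2-yl)silyloxy]phenyl}butanedioate | COC(=O)[C@H](c1ccc(O[Si](C(C)C)(C(C)C)C(C)C)cc1)[C@@H](Cc1ccc(OCc2ccccc2)cc1)C(=O)OCC[Si](C)(C)C | intermediate
16 | 1-methyl 4-[2-(trimethylsilyl)ethyl] (2S,3R)-3-[(4-hydroxyphenyl)methyl]-2-{4-[tri(propan-2-yl)silyloxy]phenyl}butanedioate | COC(=O)[C@H](c1ccc(O[Si](C(C)C)(C(C)C)C(C)C)cc1)[C@@H](Cc1ccc(O)cc1)C(=O)OCC[Si](C)(C)C | intermediate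
17 | 2-methylbut-3-yn-2-ol | CC(C)(O)C#C | starting material
18 | 2-methylbut-3-yn-2-yl 2,2,2-trifluoroacetate | CC(C)(OC(=O)C(F)(F)F)C#C | intermediate
19 | 1-methyl 4-[2-(trimethylsilyl)ethyl] (2S,3R)-3-{[4-(2-methylbut-3-yn-2-yloxy)phenyl]methyl}-2-{4-[tri(propan-2-yl)silyloxy]phenyl}butanedioate | COC(=O)[C@H](c1ccc(O[Si](C(C)C)(C(C)C)C(C)C)cc1)[C@@H](Cc1ccc(OC(C)(C)C#C)cc1)C(=O)OCC[Si](C)(C)C | intermediate
20 | 1-methyl 4-[2-(trimethylsilyl)ethyl] (2S,3R)-3-{[4-(2-methylbut-3-en-2-yloxy)phenyl]methyl}-2-{4-[tri(propan-2-yl)silyloxy]phenyl}butanedioate | COC(=O)[C@H](c1ccc(O[Si](C(C)C)(C(C)C)C(C)C)cc1)[C@@H](Cc1ccc(OC(C)(C)C=C)cc1)C(=O)OCC[Si](C)(C)C | intermediate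
21 | 1-methyl 4-[2-(trimethylsilyl)ethyl] (2S,3R)-3-{[3-(3-methylbut-2-enyl)-4-oxocyclohexa-1,5-dien-1-yl]methyl}-2-{4-[tri(propan-2-yl)silyloxy]phenyl}butanedioate (ring sp3 centre not defined) | COC(=O)[C@H](c1ccc(O[Si](C(C)C)(C(C)C)C(C)C)cc1)[C@@H](CC1=CC(CC=C(C)C)C(=O)C=C1)C(=O)OCC[Si](C)(C)C | intermediate
22 | 1-methyl 4-[2-(trimethylsilyl)ethyl] (2S,3R)-3-{[4-hydroxy-3-(3-methylbut-2-enyl)phenyl]methyl}-2-{4-[tri(propan-2-yl)silyloxy]phenyl}butanedioate | COC(=O)[C@H](c1ccc(O[Si](C(C)C)(C(C)C)C(C)C)cc1)[C@@H](Cc1ccc(O)c(CC=C(C)C)c1)C(=O)OCC[Si](C)(C)C | intermediate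
23 | asperteretal G1, (2R,3S)-2-{[4-hydroxy-3-(3-methylbut-2-enyl)phenyl]methyl}-3-(4-hydroxyphenyl)-4-methoxy-4-oxobutanoic acid | COC(=O)[C@H](c1ccc(O)cc1)[C@@H](Cc1ccc(O)c(CC=C(C)C)c1)C(=O)O | target

## Step count and least certain steps

Total: 15 steps. Longest linear sequence: 14 steps (steps 1–5 and 7–15); step 6 prepares the ring-A bromide.

**Step 14 (key step).** The most likely failure is thermal fragmentation of the tertiary allyl ether, with loss of the C5 unit as a diene and return of the phenol, before the sigmatropic shift occurs. Acid-triggered cyclisation of the product onto its prenyl group during prolonged heating is the second risk. Fallback, from 16 back to 22: the ring-B phenol of 16 is brominated ortho to oxygen (N-bromosuccinimide, CH2Cl2, 0 °C; the free phenol is far more activated than the silylated ring A). This gives 1-methyl 4-[2-(trimethylsilyl)ethyl] (2S,3R)-3-[(3-bromo-4-hydroxyphenyl)methyl]-2-{4-[tri(propan-2-yl)silyloxy]phenyl}butanedioate F1. A Stille coupling of F1 with tributyl(3-methylbut-2-enyl)stannane and Pd(PPh3)4 in DMF at 80 °C then gives 22. The price is a metal-mediated allyl transfer, whose linear/branched ratio is less certain than that of the pericyclic route.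

**Step 10.** Ionisation of the mesylate may be diverted into elimination toward the ester alpha-hydrogen, or into participation by a ketal oxygen in place of the aryl group, because the migration terminus is flanked by a fully substituted carbon and an ester-bearing carbon. Fallback, from 7 back to 15:
- The dioxolanone of 7 is opened with methanol (TsOH cat., rt) to 1-methyl 4-[2-(trimethylsilyl)ethyl] (2S,3R)-3-{[4-(benzyloxy)phenyl]methyl}-2-hydroxybutanedioate F2.
- F2 is converted with (CF3SO2)2O and 2,6-lutidine at −78 °C into 1-methyl 4-[2-(trimethylsilyl)ethyl] (2S,3R)-3-{[4-(benzyloxy)phenyl]methyl}-2-(trifluoromethanesulfonyloxy)butanedioate F3.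
- F3 is displaced with inversion by lithium bis{4-[tri(propan-2-yl)silyloxy]phenyl}cuprate F4 (from 10, n-BuLi, then CuI) at −78 °C to give 15 directly.

This replaces the rearrangement with a direct substitution and has its own elimination risk.

**Step 8.** Under acid in methanol, the hemiketal may close onto the neighbouring ester to give a lactone-type pseudo-ester, or the silylethyl ester may be exchanged for methyl, in competition with ketal formation at this hindered, electron-rich aryl ketone. Fallback, from 12 back to 13:
- The hydroxyl of 12 is silylated (Me3SiCl, imidazole) to 2-(trimethylsilyl)ethyl (2R,3S)-2-{[4-(benzyloxy)phenyl]methyl}-4-oxo-4-{4-[tri(propan-2-yl)silyloxy]phenyl}-3-(trimethylsilyloxy)butanoate F5.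
- The ketone is ketalised under aprotic conditions (MeOSiMe3, Me3SiOSO2CF3 cat., CH2Cl2, −78 °C) to 2-(trimethylsilyl)ethyl (2R,3S)-2-{[4-(benzyloxy)phenyl]methyl}-4,4-dimethoxy-4-{4-[tri(propan-2-yl)silyloxy]phenyl}-3-(trimethylsilyloxy)butanoate F6.
- The labile trimethylsilyl ether is removed (K2CO3 cat., MeOH, 0 °C, short contact) to give 13.

**Step 7.** Competitive addition of the arylmagnesium reagent to the silylethyl ester would erode chemoselectivity, since the amide is deactivated by the adjacent alkoxide. Fallback, from 6 back to 12: the aryl addition is run while C4 is a carboxylate, which is inert to Grignard reagents.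
- Acid 6 is opened with the magnesium amide of N,O-dimethylhydroxylamine (excess i-PrMgCl) to (2R,3S)-2-{[4-(benzyloxy)phenyl]methyl}-3-hydroxy-4-[methoxy(methyl)amino]-4-oxobutanoic acid F7.
- F7 is treated with excess 11 to give (2R,3S)-2-{[4-(benzyloxy)phenyl]methyl}-3-hydroxy-4-oxo-4-{4-[tri(propan-2-yl)silyloxy]phenyl}butanoic acid F8.
- F8 is esterified with excess 2-(trimethylsilyl)ethanol (DCC, DMAP cat., 0 °C) to 12.

**Step 12.** Base-induced epimerisation at C2 (benzylic and alpha to the ester), or base-induced loss of the aryl silyl ether followed by etherification of the wrong phenol, could occur during exposure to DBU. Fallback, from 16 directly to 20 (bypassing 19 and step 13): tert-butyl 2-methylbut-3-en-2-yl carbonate F9 is prepared from 2-methylbut-3-en-2-ol and di-tert-butyl dicarbonate. Phenol 16 is O-allylated with F9 and Pd(PPh3)4 in THF at 0 °C, without added base, through the 1,1-dimethylallyl complex of palladium, to give 20. The drawback is possible formation of the linear prenyl ether alongside the branched one, which is why the alkyne route is preferred.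

## Further compounds

F1 | step 14 | 1-methyl 4-[2-(trimethylsilyl)ethyl] (2S,3R)-3-[(3-bromo-4-hydroxyphenyl)methyl]-2-{4-[tri(propan-2-yl)silyloxy]phenyl}butanedioate | COC(=O)[C@H](c1ccc(O[Si](C(C)C)(C(C)C)C(C)C)cc1)[C@@H](Cc1ccc(O)c(Br)c1)C(=O)OCC[Si](C)(C)C
F2 | step 10 | 1-methyl 4-[2-(trimethylsilyl)ethyl] (2S,3R)-3-{[4-(benzyloxy)phenyl]methyl}-2-hydroxybutanedioate | COC(=O)[C@@H](O)[C@@H](Cc1ccc(OCc2ccccc2)cc1)C(=O)OCC[Si](C)(C)C
F3 | step 10 | 1-methyl 4-[2-(trimethylsilyl)ethyl] (2S,3R)-3-{[4-(benzyloxy)phenyl]methyl}-2-(trifluoromethanesulfonyloxy)butanedioate | COC(=O)[C@@H](OS(=O)(=O)C(F)(F)F)[C@@H](Cc1ccc(OCc2ccccc2)cc1)C(=O)OCC[Si](C)(C)C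
F4 | step 10 | lithium bis{4-[tri(propan-2-yl)silyloxy]phenyl}cuprate | [Li+].CC(C)[Si](Oc1ccc([Cu-]c2ccc(O[Si](C(C)C)(C(C)C)C(C)C)cc2)cc1)(C(C)C)C(C)C
F5 | step 8 | 2-(trimethylsilyl)ethyl (2R,3S)-2-{[4-(benzyloxy)phenyl]methyl}-4-oxo-4-{4-[tri(propan-2-yl)silyloxy]phenyl}-3-(trimethylsilyloxy)butanoate | CC(C)[Si](Oc1ccc(cc1)C(=O)[C@@H](O[Si](C)(C)C)[C@@H](Cc1ccc(OCc2ccccc2)cc1)C(=O)OCC[Si](C)(C)C)(C(C)C)C(C)C
F6 | step 8 | 2-(trimethylsilyl)ethyl (2R,3S)-2-{[4-(benzyloxy)phenyl]methyl}-4,4-dimethoxy-4-{4-[tri(propan-2-yl)silyloxy]phenyl}-3-(trimethylsilyloxy)butanoate | CC(C)[Si](Oc1ccc(cc1)C(OC)(OC)[C@@H](O[Si](C)(C)C)[C@@H](Cc1ccc(OCc2ccccc2)cc1)C(=O)OCC[Si](C)(C)C)(C(C)C)C(C)C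
F7 | step 7 | (2R,3S)-2-{[4-(benzyloxy)phenyl]methyl}-3-hydroxy-4-[methoxy(methyl)amino]-4-oxobutanoic acid | CON(C)C(=O)[C@@H](O)[C@@H](Cc1ccc(OCc2ccccc2)cc1)C(=O)O
F8 | step 7 | (2R,3S)-2-{[4-(benzyloxy)phenyl]methyl}-3-hydroxy-4-oxo-4-{4-[tri(propan-2-yl)silyloxy]phenyl}butanoic acid | CC(C)[Si](Oc1ccc(cc1)C(=O)[C@@H](O)[C@@H](Cc1ccc(OCc2ccccc2)cc1)C(=O)O)(C(C)C)C(C)C
F9 | step 12 | tert-butyl 2-methylbut-3-en-2-yl carbonate | CC(C)(C)OC(=O)OC(C)(C)C=C
A1 | alternative 1 | (2S,3S,4E)-3-{[3-bromo-4-(tert-butyldimethylsilyloxy)phenyl]methyl}-2-[4-(tert-butyldimethylsilyloxy)phenyl]hex-4-enoic acid | OC(=O)[C@H](c1ccc(O[Si](C)(C)C(C)(C)C)cc1)[C@@H](Cc1ccc(O[Si](C)(C)C(C)(C)C)c(Br)c1)/C=C/C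
A2 | alternative 1 | (2R,3E)-5-[3-bromo-4-(tert-butyldimethylsilyloxy)phenyl]pent-3-en-2-yl 2-[4-(tert-butyldimethylsilyloxy)phenyl]acetate | C[C@H](/C=C/Cc1ccc(O[Si](C)(C)C(C)(C)C)c(Br)c1)OC(=O)Cc1ccc(O[Si](C)(C)C(C)(C)C)cc1
A3 | alternative 2 | (2R,3S)-4-methoxy-2-{[3-(3-methylbut-2-enyl)-4-(triisopropylsilyloxy)phenyl]methyl}-4-oxo-3-[4-(triisopropylsilyloxy)phenyl]butanoic acid | COC(=O)[C@H](c1ccc(O[Si](C(C)C)(C(C)C)C(C)C)cc1)[C@@H](Cc1ccc(O[Si](C(C)C)(C(C)C)C(C)C)c(CC=C(C)C)c1)C(=O)O
A4 | alternative 2 | (2R,3S)-4-methoxy-2-methyl-4-oxo-3-[4-(triisopropylsilyloxy)phenyl]butanoic acid | COC(=O)[C@H](c1ccc(O[Si](C(C)C)(C(C)C)C(C)C)cc1)[C@@H](C)C(=O)O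
A5 | alternative 2 | [4-iodo-2-(3-methylbut-2-enyl)phenoxy]tri(propan-2-yl)silane | CC(C)=CCc1cc(I)ccc1O[Si](C(C)C)(C(C)C)C(C)C
A6 | alternative 3 | (2R,3S)-2-{[4-(tert-butyldimethylsilyloxy)-3-(3-methylbut-2-enyl)phenyl]methyl}-3-[4-(tert-butyldimethylsilyloxy)phenyl]-4-methoxy-4-oxobutanoic acid | COC(=O)[C@H](c1ccc(O[Si](C)(C)C(C)(C)C)cc1)[C@@H](Cc1ccc(O[Si](C)(C)C(C)(C)C)c(CC=C(C)C)c1)C(=O)O
A7 | alternative 3 | methyl (2E)-4-[4-(tert-butyldimethylsilyloxy)-3-(3-methylbut-2-enyl)phenyl]-2-[4-(tert-butyldimethylsilyloxy)phenyl]but-2-enoate | COC(=O)/C(c1ccc(O[Si](C)(C)C(C)(C)C)cc1)=C/Cc1ccc(O[Si](C)(C)C(C)(C)C)c(CC=C(C)C)c1
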